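## Structural features

The target is a depsidone in which ring A (carbons C1–C6) and ring B (carbons C1′–C6′) are joined twice, by the diaryl ether C5–O–C1′ and by the aryl ester C4–C(=O)–O–C2′, so that the seven-membered lactone ring C is closed. Ring A carries OMe at C1, H at C2, CH3 at C3 and CH2OH at C6. Ring B is fully substituted, with CH3 at C3′, OH at C4′ and the five-membered lactol ring D (a 3-hydroxyphthalide) fused across C5′ (lactone carbonyl) and C6′ (lactol carbon). The only stereocentre is the lactol carbon on C6′, which is (R) by the order ring O > OH > aryl C > H; it has no stereogenic neighbour and can epimerize through the open formyl acid, so it has to be fixed late and released under neutral aprotic conditions. The other fragile groups are the aryl ester of ring C (base, nucleophiles) and the benzylic alcohol at C6, which lies between two ring oxygens and ionizes easily in strong acid. The real difficulty is the ether, because each of its carbons has two ortho substituents (C4 and C6, C2′ and C6′). The key step exploits the meta relation of the ring A oxygens at C1 and C5, with the carbon-bearing C6 between them: a vinylketene (C1–C4) and an oxygen-substituted alkyne (C5, C6) give exactly this pattern, so the hindered ring B oxygen can first be bonded to an unhindered sp carbon and ring A then be built around it.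

## Logic of the disconnections

33 to 32. The three benzylic C–O bonds are cut: the benzyl ether at O–C4′, the benzyl ether of the C6 side chain, and the 1-phenylethyl group on the lactol oxygen. The lactol must appear only in the last operation and without acid, base or protic solvent, and hydrogenolysis does not touch the C6′–O bond. The gain is a configurationally stable acetal in place of a labile lactol. The demand is that each cleavage occurs on the side of the unhindered phenyl group.

32 to 31. Ring C is opened at its acyl carbon, cutting C4–C(=O) and C(=O)–O–C2′. The carbonyl carbon is inserted last, so ring A can be made with C4 unsubstituted and no carboxyl has to be carried through its construction. The gain is an open diaryl ether with a bromide at C4 and a free phenol at C2′. The demand is oxidative addition at a di-ortho-substituted bromide and closure of a seven-membered ring.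

31 to 29 (through 30). The exocyclic acetal C–O bond at C6′ is cut. A chiral benzylic alcohol turns the two lactol configurations into separable diastereomers that interconvert under the acetalization conditions, so the unwanted epimer 30 is re-equilibrated to 31 after each separation and is not lost. The gain is a racemic lactol as precursor. The demand is acid mild enough to spare the benzylic ether at C6 and the auxiliary.

29 to 27, 26 and 25. Only functional groups change: the allyl ester at C5′, the allyl ether at C2′ and the dioxolane at C6′ are restored, then the O–CH3 bond at C1 and the C4–Br bond are removed. Allyl and dioxolane were chosen so that the whole unmasking needs zerovalent palladium and dilute acid only. A tert-butyl ester next to an acetal was rejected, because the ester carbonyl traps the oxocarbenium ion and the ester is lost whenever that acetal is made or cleaved under acid. The demand on 25 is bromination para to its phenol.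

25 to 15 and 20. The C1–C6 and C4–C5 bonds of ring A are cut. This removes the hindered aryl–oxygen coupling altogether and reduces ring A to a four-carbon ketone and a two-carbon alkyne. The demand is the correct orientation of the ketene–alkyne addition.

15 to 11 and 13, and 13 to 12; 20 to 19, and 19 to 16 and 17. The O–C(sp) bond is cut back to a phenol and a 1,1-dibromoalkene, which comes from an aldehyde by one-carbon homologation. The cyclobutenone is cut into a ketene and an alkyne. Both are short, known sequences; the demand is that a phenoxide with two ortho substituents still couples.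

11 back to 1. The C5′–carboxyl bond is cut to a bromide (8), the acetal to an aldehyde (7), the C6′–CHO bond to a phenol (6), and the C1′–O bond to a formyl group (4). The ether and bromine substituents are then removed in turn (3, 2, 1). Every substituent enters at the only position its directing groups allow, and the carboxyl enters under basic conditions after the acetal. The demand is a clean bromine–lithium exchange in the presence of a phenoxide.

## Other disconnections considered

Alternative 1: The cut is inside ring D, at C5′–C(=O) and at the acyl C–O bond, leading back to the bromo aldehyde A1. In the forward step Pd(OAc)2, a chiral bisphosphine, CO and benzyl alcohol would convert the C5′ bromide of A1 into its acylpalladium derivative. After reversible addition of benzyl alcohol to the formyl group, one enantiomeric form of the adduct would be acylated at oxygen to give A2. In its favour, ring D and the stereocentre would be made in one catalytic operation without an auxiliary, and the racemic version (alkoxycarbonylation of 2-bromobenzaldehydes to 3-alkoxyphthalides) is an established reaction type. A2 is also the very compound that one hydrogenolysis converts into the target. Against it, the enantio-determining event is the capture of a weakly bound, fast-racemizing adduct by an acyl group whose chiral ligand is remote. Direct alcoholysis of the acylpalladium by benzyl alcohol before ring closure would bypass the chiral environment and erode the selectivity. The bromide lies between OBn and CHO. A1 also still needs ring A, the ether and ring C to be made, so this is an endgame and not an answer to the main difficulty. Merged with the chosen benzannulation, it would require two aryl bromides to be carbonylated in a controlled order. On stereochemical economy it is better than the chosen plan (catalytic control instead of separation and re-equilibration). On step count it is equal or one step shorter. On mechanistic certainty it is weaker.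

Alternative 2: The cut is the C5–O ether bond, made last, with ring A at the cyclohexane-1,3-dione level and already esterified to O–C2′ (A3). In the forward step toluenesulfonic acid with removal of water would condense the C1′ phenol with the C5 carbonyl to give the vinylogous ester A4; dehydrogenation and O-methylation would follow. In its favour, the ether is formed by a metal-free condensation whose steric cost is paid intramolecularly, ring C closes in the same step, and the C4 carboxyl arrives with the fragment. On these three points it is the equal or the better of the chosen plan, which needs separate bromination and carbonylation. Against it, A3 is an aryl ester of a β-keto acid and is prone to acyl transfer and ketene loss on heating with acid. The CH2OBn group between two carbonyls can be lost by β-elimination. The free aldehyde at C6′ is exposed to the acid. The later aromatization has to oxidize ring A in the presence of benzylic ethers and an aldehyde. The two stereocentres of A4 are destroyed again, and the dione fragment of A3 would itself take several steps to prepare. Overall the mechanism is simpler than a pericyclic cascade but the intermediates are more fragile, and the route would probably be one or two steps longer after the key step.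

Alternative 3: The cut removes the C5–O ether bond and the C6–carboxyl bond together. In the forward step CsF would generate the C5–C6 aryne from silyl triflate A5 under CO2; the phenoxide of A6 would add at C5 and the C6 aryl anion would be carboxylated, giving A7. In its favour, arynes accept very hindered phenoxides at room temperature. The union is fully convergent, and C4 already carries its carboxyl, so neither halogenation nor carbonylation is needed. On convergence and on avoiding the palladium step it is better than the chosen plan. Against it, the aryne is flanked by a methoxy group (which directs the nucleophile to C5) and an ester (which directs it to C6), so the regiochemistry is not secured. The aryl anion must be carboxylated faster than it is protonated or attacks the neighbouring ester. The C6 acid then has to be reduced to CH2OH beside three other carboxyl derivatives. A5 would need about as many steps as ring B, and A6 carries the tert-butyl ester and acetal pairing criticized above. The chosen plan brings C6 in at the alcohol oxidation state and controls regiochemistry electronically, and the total step counts would probably be similar.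

Key step: step 12

Remark on the chemistry: the lactol carbon C6′ epimerizes through ring opening in acid, base or protic media; it is assumed to keep its configuration in neutral ethyl acetate, so the last step and its work-up avoid all three.

## Route

Step 1
Reactants: 1 2,4-dihydroxy-3-methylbenzaldehyde
Product: 2 4-(benzyloxy)-2-hydroxy-3-methylbenzaldehyde
Conditions: BnBr (1.05 equiv), K2CO3, KI (cat.), MeCN, 60 °C
Reagents that add atoms: benzyl bromide, BrCc1ccccc1
Why: Williamson etherification; the 4-OH is the more acidic phenol (para to the formyl group) and the 2-OH is hydrogen-bonded to the carbonyl and flanked by CHO and CH3, so one equivalent of benzyl bromide with a weak base should alkylate O-4 only.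

Step 2
Reactants: 2 4-(benzyloxy)-2-hydroxy-3-methylbenzaldehyde
Product: 3 4-(benzyloxy)-5-bromo-2-hydroxy-3-methylbenzaldehyde
Conditions: NBS, MeCN, 0 °C
Reagents that add atoms: N-bromosuccinimide, O=C1CCC(=O)N1Br
Why: Electrophilic aromatic bromination; C5 is para to the free phenol and ortho to the benzyloxy group whereas C6 is meta to both oxygens, so the 5-bromide should form alone.

Step 3
Reactants: 3 4-(benzyloxy)-5-bromo-2-hydroxy-3-methylbenzaldehyde
Product: 4 2-(allyloxy)-4-(benzyloxy)-5-bromo-3-methylbenzaldehyde
Conditions: allyl bromide, K2CO3, DMF, 50 °C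
Reagents that add atoms: allyl bromide, C=CCBr
Why: Williamson etherification of the remaining hydrogen-bonded phenol under more forcing conditions; allyl is chosen because it later leaves under neutral palladium catalysis and does not migrate between neighbouring oxygens.

Step 4
Reactants: 4 2-(allyloxy)-4-(benzyloxy)-5-bromo-3-methylbenzaldehyde
Product: 6 2-(allyloxy)-4-(benzyloxy)-5-bromo-3-methylphenol, via aryl formate 5 (not isolated)
Conditions: 30% H2O2, H2SO4 (cat.), MeOH, rt
Reagents that add atoms: hydrogen peroxide, OO
Why: Dakin oxidation (acid-catalysed Baeyer–Villiger-type aryl migration); the aryl group has ortho- and para-alkoxy donors and migrates in preference to hydrogen, the formate is methanolysed in the same pot, and hydrogen peroxide without a peracid or metal should leave the allyl double bond alone.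

Step 5
Reactants: 6 2-(allyloxy)-4-(benzyloxy)-5-bromo-3-methylphenol
Product: 7 3-(allyloxy)-5-(benzyloxy)-6-bromo-2-hydroxy-4-methylbenzaldehyde
Conditions: MgCl2, Et3N, (CH2O)n, MeCN, reflux, argon
Reagents that add atoms: paraformaldehyde (formaldehyde), C=O
Why: Casnati–Skattebøl ortho-formylation; the magnesium phenoxide delivers formaldehyde to the carbon ortho to the hydroxyl, which is the only free position of the ring, and a second formaldehyde takes up hydride to give the aldehyde.

Step 6
Reactants: 7 3-(allyloxy)-5-(benzyloxy)-6-bromo-2-hydroxy-4-methylbenzaldehyde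
Product: 8 2-(allyloxy)-4-(benzyloxy)-5-bromo-6-(1,3-dioxolan-2-yl)-3-methylphenol
Conditions: HOCH2CH2OH, TsOH·H2O (cat.), toluene, reflux (Dean–Stark)
Reagents that add atoms: ethylene glycol, OCCO
Why: Acid-catalysed acetalization with azeotropic removal of water; a cyclic acetal is used because it is stable beside a free ortho phenol and under the basic coupling to come, and at this stage the molecule holds no acid-labile ester or ether.

Step 7
Reactants: 8 2-(allyloxy)-4-(benzyloxy)-5-bromo-6-(1,3-dioxolan-2-yl)-3-methylphenol
Product: 11 allyl 4-(allyloxy)-6-(benzyloxy)-2-(1,3-dioxolan-2-yl)-3-hydroxy-5-methylbenzoate, via dilithio species 9 (not isolated), via allyl carbonate 10 (not isolated)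
Conditions: n-BuLi (2.2 equiv), THF, −78 °C; inverse addition to ClCO2CH2CH=CH2 (3 equiv), −78 → 0 °C; then K2CO3 (cat.), MeOH, rt
Reagents that add atoms: allyl chloroformate, C=CCOC(=O)Cl
Why: Deprotonation and bromine–lithium exchange give an aryllithium held between the benzyloxy and dioxolane oxygens, which is C-acylated by the chloroformate while the phenoxide is carbonated; the unhindered aryl carbonate is then methanolysed selectively because the new benzoate is blocked on both sides, and the carboxyl enters under basic conditions after the acetal, so ester and acetal never meet acid together.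

Step 8
Reactants: 12 benzyloxyacetaldehyde
Product: 13 [(3,3-dibromoprop-2-en-1-yl)oxy]methylbenzene
Conditions: CBr4, PPh3, CH2Cl2, 0 °C
Reagents that add atoms: carbon tetrabromide, BrC(Br)(Br)Br
Why: Ramirez gem-dibromoolefination (first stage of the Corey–Fuchs sequence) of an aldehyde with the ylide from CBr4 and PPh3.

Step 9
Reactants: 11 allyl 4-(allyloxy)-6-(benzyloxy)-2-(1,3-dioxolan-2-yl)-3-hydroxy-5-methylbenzoate, 13 [(3,3-dibromoprop-2-en-1-yl)oxy]methylbenzene
Product: 15 allyl 4-(allyloxy)-6-(benzyloxy)-3-{[3-(benzyloxy)prop-1-yn-1-yl]oxy}-2-(1,3-dioxolan-2-yl)-5-methylbenzoate, via bromoenol ether 14 (not isolated)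
Conditions: CuI (10 mol%), 2,2′-bipyridine (20 mol%), K3PO4, toluene, 110 °C; then KOtBu, 1,4-dioxane, rt
Reagents that add atoms: none
Why: Copper-catalysed C–O coupling of a phenol with a 1,1-dibromoalkene (monovalent copper with a bipyridine ligand) at the less hindered bromine trans to the chain, then anti E2 loss of HBr with tert-butoxide to the ynol ether; the hindered oxygen is bonded to a carbon that has no ortho neighbours, and the di-ortho-substituted allyl ester should resist tert-butoxide at room temperature.

Step 10
Reactants: 16 trichloroacetyl chloride, 17 propyne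
Product: 19 4,4-dichloro-3-methylcyclobut-2-en-1-one, via dichloroketene 18 (not isolated)
Conditions: Zn–Cu couple, Et2O/DME, 0 °C → rt, excess propyne
Reagents that add atoms: none
Why: Zinc dechlorination of the acid chloride gives dichloroketene, which adds [2+2] to the alkyne with its carbonyl carbon at the terminal alkyne carbon, as in the standard preparation of 3-alkyl-4,4-dichlorocyclobutenones.

Step 11
Reactants: 19 4,4-dichloro-3-methylcyclobut-2-en-1-one
Product: 20 3-methylcyclobut-2-en-1-one
Conditions: Zn, AcOH, TMEDA, EtOH, 0 °C → rt
Reagents that add atoms: none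
Why: Reductive dechlorination with zinc in buffered acetic acid, the usual way from 4,4-dichlorocyclobutenones to cyclobutenones; the volatile product is used as a solution soon after it is made.

Step 12
Reactants: 15 allyl 4-(allyloxy)-6-(benzyloxy)-3-{[3-(benzyloxy)prop-1-yn-1-yl]oxy}-2-(1,3-dioxolan-2-yl)-5-methylbenzoate, 20 3-methylcyclobut-2-en-1-one
Product: 25 allyl 4-(allyloxy)-6-(benzyloxy)-3-{2-[(benzyloxy)methyl]-3-hydroxy-5-methylphenoxy}-2-(1,3-dioxolan-2-yl)-5-methylbenzoate, via vinylketene 21 (not isolated), via vinylcyclobutenone 22 (not isolated), via dienylketene 23 (not isolated), via cyclohexadienone 24 (not isolated)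
Conditions: toluene, 80 → 110 °C, sealed tube, 20 (2 equiv)
Reagents that add atoms: none
Why: On heating, 20 undergoes strain-releasing 4π electrocyclic opening to vinylketene 21. The electron-rich ynol ether 15 adds to the ketene C=C in a [2+2] cycloaddition in which the ketene carbonyl carbon (future C1) bonds to the nucleophilic β-carbon of the alkyne (C6) and the ketene α-carbon (C4) bonds to the oxygen-bearing carbon (C5), giving 22. Its 4π opening gives dienylketene 23, and ring A closes by thermal disrotatory 6π electrocyclization, which re-forms the C1–C2 bond and gives dienone 24; tautomerization gives phenol 25. The closest known reaction is the Danheiser benzannulation of cyclobutenones with alkoxy- and siloxyalkynes, of which an aryloxyalkyne is a less nucleophilic member of the same class. No stereocentre is formed. The selectivity needed is the orientation of the [2+2] step, and it is set by the polarization of the ynol ether by its oxygen lone pair against the electrophilic central carbon of the ketene, so that C6 ends between the two oxygens. The aryloxy group has no C–H β to oxygen, so the retro-ene fragmentation that limits alkyl ynol ethers is not available, both ortho positions of ring B are blocked against sigmatropic diversion, and the allyl groups, the ester and the acetal are not ketenophiles. The hindered ring B oxygen stays a spectator on a linear carbon while the new ring is built around it.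

Step 13
Reactants: 25 allyl 4-(allyloxy)-6-(benzyloxy)-3-{2-[(benzyloxy)methyl]-3-hydroxy-5-methylphenoxy}-2-(1,3-dioxolan-2-yl)-5-methylbenzoate
Product: 26 allyl 4-(allyloxy)-6-(benzyloxy)-3-{2-[(benzyloxy)methyl]-6-bromo-3-hydroxy-5-methylphenoxy}-2-(1,3-dioxolan-2-yl)-5-methylbenzoate
Conditions: NBS (1.0 equiv), MeCN, −20 °C
Reagents that add atoms: N-bromosuccinimide, O=C1CCC(=O)N1Br
Why: Electrophilic bromination of a 3,5-disubstituted phenol; C4 is para to the free hydroxyl (the strongest donor) and ortho to the aryloxy group while C2 is ortho to the hydroxyl, so para attack should dominate in acetonitrile at low temperature; ring B has no free position and the allyl double bonds are far less reactive than the phenol.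

Step 14
Reactants: 26 allyl 4-(allyloxy)-6-(benzyloxy)-3-{2-[(benzyloxy)methyl]-6-bromo-3-hydroxy-5-methylphenoxy}-2-(1,3-dioxolan-2-yl)-5-methylbenzoate
Product: 27 allyl 4-(allyloxy)-6-(benzyloxy)-3-{2-[(benzyloxy)methyl]-6-bromo-3-methoxy-5-methylphenoxy}-2-(1,3-dioxolan-2-yl)-5-methylbenzoate
Conditions: MeI, K2CO3, acetone, 40 °C
Reagents that add atoms: iodomethane, CI
Why: Williamson O-methylation of the only acidic group in the molecule.

Step 15
Reactants: 27 allyl 4-(allyloxy)-6-(benzyloxy)-3-{2-[(benzyloxy)methyl]-6-bromo-3-methoxy-5-methylphenoxy}-2-(1,3-dioxolan-2-yl)-5-methylbenzoate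
Product: 29 7-(benzyloxy)-4-{2-[(benzyloxy)methyl]-6-bromo-3-methoxy-5-methylphenoxy}-3,5-dihydroxy-6-methylisobenzofuran-1(3H)-one (racemic at C3), via hydroxy acid 28 (not isolated)
Conditions: Pd(PPh3)4 (5 mol%), morpholine, THF, rt; then 1 M HCl, THF/H2O, rt
Reagents that add atoms: water, O
Why: Tsuji–Trost deallylation; zerovalent palladium ionizes the allyl ester and the allyl aryl ether and morpholine takes up both allyl groups, while the hindered electron-rich aryl bromide should not undergo oxidative addition at room temperature; dilute acid then hydrolyses the dioxolane with neighbouring-group help from the new carboxylic acid and the formyl acid closes to the lactol, with no strong acid that could ionize the benzylic ether at C6.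

Step 16
Reactants: 29 7-(benzyloxy)-4-{2-[(benzyloxy)methyl]-6-bromo-3-methoxy-5-methylphenoxy}-3,5-dihydroxy-6-methylisobenzofuran-1(3H)-one
Product: 31 (3R)-7-(benzyloxy)-4-{2-[(benzyloxy)methyl]-6-bromo-3-methoxy-5-methylphenoxy}-5-hydroxy-6-methyl-3-[(1S)-1-phenylethoxy]isobenzofuran-1(3H)-one, via (3S) acetal epimer 30 (not isolated)
Conditions: (S)-1-phenylethanol (3 equiv), CSA (10 mol%), 4 Å MS, CH2Cl2, rt → 35 °C; chromatography, then re-equilibration of the unpurified (3S)-rich fractions under the same conditions
Reagents that add atoms: (S)-1-phenylethanol, C[C@H](O)c1ccccc1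
Why: Acid-catalysed pseudo-ester formation (Fischer-type acetalization of a 3-hydroxyphthalide) gives both C3 epimers, which are diastereomers because of the (S)-1-phenylethyl group and interconvert through the ring-stabilized oxocarbenium ion as long as acid and the alcohol are present. The (3S) epimer 30 is therefore only a way station: each time the (3R) epimer 31 is taken out by chromatography, the remainder is returned to the acid and re-equilibrated, and this sets the configuration at C6′. The mild acid near room temperature should spare the benzylic ether at C6 and avoid ionization of the auxiliary alcohol.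

Step 17
Reactants: 31 (3R)-7-(benzyloxy)-4-{2-[(benzyloxy)methyl]-6-bromo-3-methoxy-5-methylphenoxy}-5-hydroxy-6-methyl-3-[(1S)-1-phenylethoxy]isobenzofuran-1(3H)-one
Product: 32 depsidone with ring C closed (C4–C(=O)–O–C2′) that carries OMe at C1, CH3 at C3, CH2OBn at C6, CH3 at C3′, OBn at C4′ and ring D as the (R) acetal of (S)-1-phenylethanol at C6′
Conditions: Pd(OAc)2 (10 mol%), Xantphos (12 mol%), CO (1 atm), Et3N, toluene, 90 °C, 0.01 M
Reagents that add atoms: carbon monoxide, [C-]#[O+]
Why: Palladium-catalysed carbonylative lactonization (aryloxycarbonylation); zerovalent palladium with Xantphos adds to the C4–Br bond, CO inserts, and the C2′ phenoxide attacks the acylpalladium intramolecularly to close the seven-membered ring C; the acetal stereocentre is untouched because no acid is present, and high dilution favours ring closure over oligomers.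

Step 18
Reactants: 32 depsidone (R) acetal of (S)-1-phenylethanol
Product: 33 target depsidone with OMe at C1, CH3 at C3, CH2OH at C6, CH3 at C3′, OH at C4′ and ring D as the (R) lactol at C6′
Conditions: H2 (1 atm), 10% Pd/C, EtOAc, rt; filtration and evaporation below rt
Reagents that add atoms: none
Why: Heterogeneous hydrogenolysis of three benzylic C–O bonds; each should be cleaved on the side of the unhindered phenyl group because the C6 side chain and C6′ sit on fully substituted rings that adsorb poorly, and since the C6′–O bond is not broken the lactol is released with retention of the (R) configuration in a neutral aprotic medium.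

## Compound list

1 | 2,4-dihydroxy-3-methylbenzaldehyde | O=Cc1ccc(O)c(C)c1O | starting material
2 | 4-(benzyloxy)-2-hydroxy-3-methylbenzaldehyde | O=Cc1ccc(OCc2ccccc2)c(C)c1O | intermediate
3 | 4-(benzyloxy)-5-bromo-2-hydroxy-3-methylbenzaldehyde | O=Cc1cc(Br)c(OCc2ccccc2)c(C)c1O | intermediate
4 | 2-(allyloxy)-4-(benzyloxy)-5-bromo-3-methylbenzaldehyde | O=Cc1cc(Br)c(OCc2ccccc2)c(C)c1OCC=C | intermediate
5 | 2-(allyloxy)-4-(benzyloxy)-5-bromo-3-methylphenyl formate | O=COc1cc(Br)c(OCc2ccccc2)c(C)c1OCC=C | intermediate (not isolated)
6 | 2-(allyloxy)-4-(benzyloxy)-5-bromo-3-methylphenol | Oc1cc(Br)c(OCc2ccccc2)c(C)c1OCC=C | intermediate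
7 | 3-(allyloxy)-5-(benzyloxy)-6-bromo-2-hydroxy-4-methylbenzaldehyde | O=Cc1c(Br)c(OCc2ccccc2)c(C)c(OCC=C)c1O | intermediate
8 | 2-(allyloxy)-4-(benzyloxy)-5-bromo-6-(1,3-dioxolan-2-yl)-3-methylphenol | Oc1c(OCC=C)c(C)c(OCc2ccccc2)c(Br)c1C1OCCO1 | intermediate
9 | lithium 2-(allyloxy)-4-(benzyloxy)-6-(1,3-dioxolan-2-yl)-5-lithio-3-methylphenolate | [Li]Oc1c(OCC=C)c(C)c(OCc2ccccc2)c([Li])c1C1OCCO1 | intermediate (not isolated)
10 | allyl 4-(allyloxy)-3-{[(allyloxy)carbonyl]oxy}-6-(benzyloxy)-2-(1,3-dioxolan-2-yl)-5-methylbenzoate | C=CCOC(=O)Oc1c(OCC=C)c(C)c(OCc2ccccc2)c(C(=O)OCC=C)c1C1OCCO1 | intermediate (not isolated)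
11 | allyl 4-(allyloxy)-6-(benzyloxy)-2-(1,3-dioxolan-2-yl)-3-hydroxy-5-methylbenzoate (ring B phenol) | Oc1c(OCC=C)c(C)c(OCc2ccccc2)c(C(=O)OCC=C)c1C1OCCO1 | intermediate
12 | benzyloxyacetaldehyde | O=CCOCc1ccccc1 | starting material
13 | [(3,3-dibromoprop-2-en-1-yl)oxy]methylbenzene | BrC(Br)=CCOCc1ccccc1 | intermediate
14 | allyl 4-(allyloxy)-6-(benzyloxy)-3-{[(1Z)-3-(benzyloxy)-1-bromoprop-1-en-1-yl]oxy}-2-(1,3-dioxolan-2-yl)-5-methylbenzoate | c1ccccc1COC/C=C(Br)/Oc1c(OCC=C)c(C)c(OCc2ccccc2)c(C(=O)OCC=C)c1C1OCCO1 | intermediate (not isolated)
15 | allyl 4-(allyloxy)-6-(benzyloxy)-3-{[3-(benzyloxy)prop-1-yn-1-yl]oxy}-2-(1,3-dioxolan-2-yl)-5-methylbenzoate (aryl ynol ether) | c1ccccc1COCC#COc1c(OCC=C)c(C)c(OCc2ccccc2)c(C(=O)OCC=C)c1C1OCCO1 | intermediate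
16 | trichloroacetyl chloride | O=C(Cl)C(Cl)(Cl)Cl | starting material
17 | propyne | CC#C | starting material
18 | dichloroketene | O=C=C(Cl)Cl | intermediate (not isolated)
19 | 4,4-dichloro-3-methylcyclobut-2-en-1-one | CC1=CC(=O)C1(Cl)Cl | intermediate
20 | 3-methylcyclobut-2-en-1-one | CC1=CC(=O)C1 | intermediate
21 | 3-methylbuta-1,3-dien-1-one (vinylketene) | C=C(C)C=C=O | intermediate (not isolated)
22 | allyl 4-(allyloxy)-6-(benzyloxy)-3-({2-[(benzyloxy)methyl]-3-oxo-4-(prop-1-en-2-yl)cyclobut-1-en-1-yl}oxy)-2-(1,3-dioxolan-2-yl)-5-methylbenzoate (racemic) | C=C(C)C1C(=O)C(COCc2ccccc2)=C1Oc1c(OCC=C)c(C)c(OCc2ccccc2)c(C(=O)OCC=C)c1C1OCCO1 | intermediate (not isolated)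
23 | dienylketene O=C=C(CH2OBn)–C(OAr)=CH–C(CH3)=CH2 with ketenyl and isopropenyl groups cis on the central double bond (Ar = ring B of 15) | O=C=C(COCc1ccccc1)/C(Oc1c(OCC=C)c(C)c(OCc2ccccc2)c(C(=O)OCC=C)c1C1OCCO1)=C\C(C)=C | intermediate (not isolated)
24 | 3-aryloxy-2-[(benzyloxy)methyl]-5-methylcyclohexa-2,4-dien-1-one (aryl = ring B of 15) | O=C1CC(C)=CC(Oc2c(OCC=C)c(C)c(OCc3ccccc3)c(C(=O)OCC=C)c2C2OCCO2)=C1COCc1ccccc1 | intermediate (not isolated)
25 | allyl 4-(allyloxy)-6-(benzyloxy)-3-{2-[(benzyloxy)methyl]-3-hydroxy-5-methylphenoxy}-2-(1,3-dioxolan-2-yl)-5-methylbenzoate | Oc1cc(C)cc(Oc2c(OCC=C)c(C)c(OCc3ccccc3)c(C(=O)OCC=C)c2C2OCCO2)c1COCc1ccccc1 | intermediate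
26 | allyl 4-(allyloxy)-6-(benzyloxy)-3-{2-[(benzyloxy)methyl]-6-bromo-3-hydroxy-5-methylphenoxy}-2-(1,3-dioxolan-2-yl)-5-methylbenzoate | Oc1cc(C)c(Br)c(Oc2c(OCC=C)c(C)c(OCc3ccccc3)c(C(=O)OCC=C)c2C2OCCO2)c1COCc1ccccc1 | intermediate
27 | allyl 4-(allyloxy)-6-(benzyloxy)-3-{2-[(benzyloxy)methyl]-6-bromo-3-methoxy-5-methylphenoxy}-2-(1,3-dioxolan-2-yl)-5-methylbenzoate | COc1cc(C)c(Br)c(Oc2c(OCC=C)c(C)c(OCc3ccccc3)c(C(=O)OCC=C)c2C2OCCO2)c1COCc1ccccc1 | intermediate
28 | 6-(benzyloxy)-3-{2-[(benzyloxy)methyl]-6-bromo-3-methoxy-5-methylphenoxy}-2-(1,3-dioxolan-2-yl)-4-hydroxy-5-methylbenzoic acid | COc1cc(C)c(Br)c(Oc2c(O)c(C)c(OCc3ccccc3)c(C(=O)O)c2C2OCCO2)c1COCc1ccccc1 | intermediate (not isolated)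
29 | 7-(benzyloxy)-4-{2-[(benzyloxy)methyl]-6-bromo-3-methoxy-5-methylphenoxy}-3,5-dihydroxy-6-methylisobenzofuran-1(3H)-one (racemic at C3) | COc1cc(C)c(Br)c(Oc2c(O)c(C)c(OCc3ccccc3)c3c2C(O)OC3=O)c1COCc1ccccc1 | intermediate
30 | (3S)-7-(benzyloxy)-4-{2-[(benzyloxy)methyl]-6-bromo-3-methoxy-5-methylphenoxy}-5-hydroxy-6-methyl-3-[(1S)-1-phenylethoxy]isobenzofuran-1(3H)-one (epimer, re-equilibrated in the flask) | COc1cc(C)c(Br)c(Oc2c(O)c(C)c(OCc3ccccc3)c3c2[C@@H](O[C@@H](C)c2ccccc2)OC3=O)c1COCc1ccccc1 | intermediate (not isolated)
31 | (3R)-7-(benzyloxy)-4-{2-[(benzyloxy)methyl]-6-bromo-3-methoxy-5-methylphenoxy}-5-hydroxy-6-methyl-3-[(1S)-1-phenylethoxy]isobenzofuran-1(3H)-one | COc1cc(C)c(Br)c(Oc2c(O)c(C)c(OCc3ccccc3)c3c2[C@H](O[C@@H](C)c2ccccc2)OC3=O)c1COCc1ccccc1 | intermediate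
32 | depsidone: ring A with OMe (C1), CH3 (C3), CH2OBn (C6); ring B with CH3 (C3′), OBn (C4′); ring D lactone whose C6′ carbon is (R) and carries the (1S)-1-phenylethoxy group | COc1cc(C)c2c(c1COCc1ccccc1)Oc1c(c(C)c(OCc3ccccc3)c3c1[C@H](O[C@@H](C)c1ccccc1)OC3=O)OC2=O | intermediate
33 | target depsidone: ring A with OMe (C1), CH3 (C3), CH2OH (C6); ring B with CH3 (C3′), OH (C4′); ring D (R) lactol at C6′ | COc1cc(C)c2c(c1CO)Oc1c(c(C)c(O)c3c1[C@H](O)OC3=O)OC2=O | target

## Step count and least certain steps

Total step count: 18. Longest linear sequence: 15 steps (steps 1–7, 9, 12–18).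

Step 12 (key step). The aryloxyalkyne is a weaker ketenophile than the alkoxy- and siloxyalkynes normally used. Dimerization or polymerization of the vinylketene, acylation of the newly formed phenol by the ketene, or loss of the volatile cyclobutenone may therefore outrun the [2+2] addition at 80–110 °C. Fallback, from 15 back to 25: the same vinylketene is generated slowly at room temperature by photochemical Wolff rearrangement of 1-diazo-3-methylbut-3-en-2-one F1. F1 is made from 3-methylbut-3-en-2-one by detrifluoroacetylative diazo transfer and is irradiated in the presence of 15, so that the ketene always meets an excess of alkyne. Gentle warming then completes the ring opening and the 6π closure to 25.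

Step 9. The phenoxide of 11 has two ortho substituents, so the copper-catalysed C–O coupling may be slow. The tert-butoxide used for dehydrobromination may also isomerize the propargylic ether to an allene. Fallback, from 11 back to 15: the phenoxide is added to trichloroethylene (K2CO3, DMF), which gives allyl 4-(allyloxy)-6-(benzyloxy)-3-{[(E)-1,2-dichloroethenyl]oxy}-2-(1,3-dioxolan-2-yl)-5-methylbenzoate F2. Treatment of F2 with n-BuLi (2.2 equiv, −78 °C) and then benzyl chloromethyl ether gives 15 directly. The di-ortho-substituted ester is expected to survive the short exposure to n-BuLi at low temperature.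

Step 17. Oxidative addition at the di-ortho-substituted, electron-rich C4 bromide may be slow, so that protodebromination or intermolecular ester formation competes with closure of the seven-membered ring. Fallback, from 27 back to 32, by classical lactonization of a seco acid: bromine–magnesium exchange on 27 with n-Bu3MgLi (THF, −10 °C) and quenching with CO2 gives 2-{2-(allyloxy)-5-[(allyloxy)carbonyl]-4-(benzyloxy)-6-(1,3-dioxolan-2-yl)-3-methylphenoxy}-3-[(benzyloxy)methyl]-4-methoxy-6-methylbenzoic acid F3 (carboxyl at C4). The conditions of step 15 convert it into the lactol acid F4, and the conditions of step 16, with the same separation and re-equilibration, give the (3R) 1-phenylethyl acetal acid F5. Lactonization of the C4 acid onto the C2′ phenol (EDC·HCl, DMAP, CH2Cl2, high dilution) then closes ring C and gives 32.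

Step 18. Hydrogenolysis of the hindered secondary benzylic acetal ether may be slow. Prolonged exposure would then bring over-reduction of the benzylic C–O bonds at the C6 side chain or at C6′, or erosion of configuration at C6′ by adventitious acid on the catalyst. Fallback, from 29 back to 33: 29 is acetalized with benzyl alcohol (CSA, 4 Å MS, CH2Cl2) to racemic 3,7-bis(benzyloxy)-4-{2-[(benzyloxy)methyl]-6-bromo-3-methoxy-5-methylphenoxy}-5-hydroxy-6-methylisobenzofuran-1(3H)-one F6. Preparative chromatography on a chiral phase gives the (3R) benzyl acetal F7, and the conditions of step 17 close ring C to the depsidone (R) benzyl acetal F8. Hydrogenolysis of its three primary benzyl groups (H2, Pd/C, EtOAc), which all cleave under the mildest conditions, gives 33.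

## Further compounds

F1 | step 12 | 1-diazo-3-methylbut-3-en-2-one | C=C(C)C(=O)C=[N+]=[N-]
F2 | step 9 | allyl 4-(allyloxy)-6-(benzyloxy)-3-{[(E)-1,2-dichloroethenyl]oxy}-2-(1,3-dioxolan-2-yl)-5-methylbenzoate | Cl/C=C(/Cl)Oc1c(OCC=C)c(C)c(OCc2ccccc2)c(C(=O)OCC=C)c1C1OCCO1
F3 | step 17 | seco acid: 27 with CO2H in place of Br at C4 | COc1cc(C)c(C(=O)O)c(Oc2c(OCC=C)c(C)c(OCc3ccccc3)c(C(=O)OCC=C)c2C2OCCO2)c1COCc1ccccc1
F4 | step 17 | lactol acid: 29 with CO2H in place of Br at C4 (racemic at C3 of ring D) | COc1cc(C)c(C(=O)O)c(Oc2c(O)c(C)c(OCc3ccccc3)c3c2C(O)OC3=O)c1COCc1ccccc1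
F5 | step 17 | (3R) acetal acid: 31 with CO2H in place of Br at C4 | COc1cc(C)c(C(=O)O)c(Oc2c(O)c(C)c(OCc3ccccc3)c3c2[C@H](O[C@@H](C)c2ccccc2)OC3=O)c1COCc1ccccc1
F6 | step 18 | racemic 3,7-bis(benzyloxy)-4-{2-[(benzyloxy)methyl]-6-bromo-3-methoxy-5-methylphenoxy}-5-hydroxy-6-methylisobenzofuran-1(3H)-one | COc1cc(C)c(Br)c(Oc2c(O)c(C)c(OCc3ccccc3)c3c2C(OCc2ccccc2)OC3=O)c1COCc1ccccc1
F7 | step 18 | (3R)-3,7-bis(benzyloxy)-4-{2-[(benzyloxy)methyl]-6-bromo-3-methoxy-5-methylphenoxy}-5-hydroxy-6-methylisobenzofuran-1(3H)-one | COc1cc(C)c(Br)c(Oc2c(O)c(C)c(OCc3ccccc3)c3c2[C@H](OCc2ccccc2)OC3=O)c1COCc1ccccc1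
F8 | step 18 | depsidone with CH2OBn at C6, OBn at C4′ and ring D as the (R) O-benzyl acetal | COc1cc(C)c2c(c1COCc1ccccc1)Oc1c(c(C)c(OCc3ccccc3)c3c1[C@H](OCc1ccccc1)OC3=O)OC2=O
A1 | alternative 1 | depsidone with CH2OBn at C6, OBn at C4′, Br at C5′ and CHO at C6′ | COc1cc(C)c2c(c1COCc1ccccc1)Oc1c(c(C)c(OCc3ccccc3)c(Br)c1C=O)OC2=O
A2 | alternative 1 | depsidone with ring D as the (R) O-benzyl acetal | COc1cc(C)c2c(c1COCc1ccccc1)Oc1c(c(C)c(OCc3ccccc3)c3c1[C@H](OCc1ccccc1)OC3=O)OC2=O
A3 | alternative 2 | ring B C2′ aryl ester of 3-[(benzyloxy)methyl]-6-methyl-2,4-dioxocyclohexane-1-carboxylic acid with free C1′ phenol | O=C1CC(C)C(C(=O)Oc2c(C)c(OCc3ccccc3)c(C(=O)OCC=C)c(C=O)c2O)C(=O)C1COCc1ccccc1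
A4 | alternative 2 | tetrahydro depsidone with ring A as a 3-aryloxycyclohex-2-enone (racemic trans, one enantiomer drawn) | O=C1C[C@H](C)[C@H]2C(=O)Oc3c(C)c(OCc4ccccc4)c(C(=O)OCC=C)c(C=O)c3OC2=C1COCc1ccccc1
A5 | alternative 3 | allyl 4-methoxy-6-methyl-2-{[(trifluoromethyl)sulfonyl]oxy}-3-(trimethylsilyl)benzoate | COc1cc(C)c(C(=O)OCC=C)c(OS(=O)(=O)C(F)(F)F)c1[Si](C)(C)C
A6 | alternative 3 | tert-butyl 4-(allyloxy)-6-(benzyloxy)-2-(dimethoxymethyl)-3-hydroxy-5-methylbenzoate | Oc1c(OCC=C)c(C)c(OCc2ccccc2)c(C(=O)OC(C)(C)C)c1C(OC)OC
A7 | alternative 3 | diaryl ether with a carboxylic acid at C6 and an allyl ester at C4 | COc1cc(C)c(C(=O)OCC=C)c(Oc2c(OCC=C)c(C)c(OCc3ccccc3)c(C(=O)OC(C)(C)C)c2C(OC)OC)c1C(=O)O
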